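**Retrosynthetic overview**
- Feature: without the anisole ring A, O1–C2–C3–C4–C4a–C8a of ring C is a 2,3-dihydro-4H-pyran-4-one. Its only stereocentre, C2, is the former carbonyl carbon of an aryl aldehyde.
- 14 ⇒ (O-methylation) 7-phenol 13 ⇒ (ring A: C4a–C5 and C8–C8a, Diels–Alder/aromatisation with diene 5) 5-sulfinyl-dihydropyranone 10 ⇒ (S–O, C5–S, C5–I) dihydropyranone 7.
- 7 ⇒ (ring C: C2–C3 and O1–C8a, catalytic asymmetric hetero-Diels–Alder) benzofuran aldehyde 4 + silyloxydiene 5.
- 4 ⇒ (furan ring: Sonogashira coupling/5-endo-dig closure) iodophenol 1 + alkyne 2.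
- Ring order: furan ring of the benzofuran, then ring C together with C2, then ring A last.

Key step: step 2

Remark on the chemistry: the sense of induction in step 2 ((S)-BINOL, Si-face attack, 2S) is assigned by analogy with simple aromatic aldehydes under BINOL–Ti catalysis, and the equally available (R)-ligand would be used if aldehyde 4 responded in the opposite sense; 10, 11 and 12 are mixtures at the centres erased on aromatisation, so only C2 is specified.

**Step 1**
Reactants: 1 4-hydroxy-3-iodobenzaldehyde; 2 4-ethynylanisole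
Product: 4 2-(4-methoxyphenyl)benzofuran-5-carbaldehyde, via o-alkynylphenol 3 (not isolated)
Conditions: PdCl2(PPh3)2 (3 mol %), CuI (5 mol %), Et3N (3 equiv), DMF, rt → 70 °C
Reagents that add atoms: none
Why: Sonogashira coupling of an o-iodophenol, followed in the same pot by base/metal-promoted 5-endo-dig addition of the phenol oxygen to the alkyne, is the standard one-pot entry to 2-arylbenzofurans and tolerates the para-formyl group.

**Step 2**
Reactants: 4 2-(4-methoxyphenyl)benzofuran-5-carbaldehyde; 5 (E)-1-methoxy-3-(trimethylsilyloxy)buta-1,3-diene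
Product: 7 (S)-2-[2-(4-methoxyphenyl)benzofuran-5-yl]-2,3-dihydro-4H-pyran-4-one, via silyl aldol adduct 6 (not isolated)
Conditions: (S)-BINOL (20 mol %), Ti(OiPr)4 (10 mol %), 4 Å MS, Et2O–CH2Cl2, −20 °C; then TFA (cat.), CH2Cl2, 0 °C → rt
Reagents that add atoms: none
Why: The titanium binaphtholate binds the formyl oxygen of 4, and the CH2 terminus of 5 attacks the carbonyl carbon along the Mukaiyama aldol pathway typical of BINOL–Ti catalysts, forming C2–C3 and giving 6. Acid then frees the carbinol oxygen, which adds 6-endo-trig to the methoxy-bearing enone carbon and expels methanol, forming O1–C8a (pyranone C6) and closing ring C. The closest known reaction is the catalytic enantioselective formal hetero-Diels–Alder reaction of aromatic aldehydes with this diene, applied here to a new aldehyde. C2 is set in the C–C bond-forming event, where the (S)-binaphtholate pocket tells the flat aryl group from hydrogen and leaves the Si face open; it is not touched afterwards because the C2–O bond is never broken. Only facial selectivity is needed, since diene polarity fixes the regiochemistry and the aldehyde is the sole Lewis-basic carbonyl, with the benzofuran and anisole units as spectators. Recrystallisation of 7 or 8 should allow the enantiomeric purity to be upgraded if required.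

**Step 3**
Reactants: 7 (S)-2-[2-(4-methoxyphenyl)benzofuran-5-yl]-2,3-dihydro-4H-pyran-4-one
Product: 8 (S)-5-iodo-2-[2-(4-methoxyphenyl)benzofuran-5-yl]-2,3-dihydro-4H-pyran-4-one
Conditions: I2 (1.5 equiv), pyridine–CH2Cl2 (1:1), 0 °C → rt, dark
Reagents that add atoms: iodine, SMILES II
Why: In this pyridine-mediated α-iodination of a cyclic enone (addition/iodination/elimination) C5 is both the enone α-carbon and the enol-ether β-carbon, while the buffered I2–pyridine system is too weak an electrophile for benzofuran C3 or the anisole ring and too weak a base to enolise C3 and endanger C2.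

**Step 4**
Reactants: 8 (S)-5-iodo-2-[2-(4-methoxyphenyl)benzofuran-5-yl]-2,3-dihydro-4H-pyran-4-one
Product: 9 (S)-2-[2-(4-methoxyphenyl)benzofuran-5-yl]-5-(phenylthio)-2,3-dihydro-4H-pyran-4-one
Conditions: PhSH, Bu3SnOMe, toluene, rt, MeOH stripped off (gives Bu3SnSPh); then 8, Pd(PPh3)4 (5 mol %), toluene, 80 °C
Reagents that add atoms: thiophenol (delivered as its tributyltin thiolate), SMILES Sc1ccccc1
Why: In this Migita-type (Stille-like) C–S cross-coupling of an alkenyl iodide the covalent tin thiolate keeps the medium neutral and free of thiolate anion, so conjugate addition at C6, reductive deiodination and enolisation at C3 should not compete.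

**Step 5**
Reactants: 9 (S)-2-[2-(4-methoxyphenyl)benzofuran-5-yl]-5-(phenylthio)-2,3-dihydro-4H-pyran-4-one
Product: 10 (2S)-2-[2-(4-methoxyphenyl)benzofuran-5-yl]-5-(phenylsulfinyl)-2,3-dihydro-4H-pyran-4-one (both epimers at sulfur)
Conditions: mCPBA (1.0 equiv), CH2Cl2, −78 → −30 °C
Reagents that add atoms: mCPBA, SMILES O=C(OO)c1cccc(Cl)c1
Why: In this chemoselective sulfide-to-sulfoxide oxidation sulfur is by far the most nucleophilic site at low temperature, one equivalent of peracid avoids the sulfone and spares the benzofuran C2=C3 bond, and the configuration at sulfur is irrelevant because sulfur is lost in step 6.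

**Step 6**
Reactants: 10 (2S)-2-[2-(4-methoxyphenyl)benzofuran-5-yl]-5-(phenylsulfinyl)-2,3-dihydro-4H-pyran-4-one; 5 (E)-1-methoxy-3-(trimethylsilyloxy)buta-1,3-diene (3 equiv)
Product: 13 (S)-7-hydroxy-2-[2-(4-methoxyphenyl)benzofuran-5-yl]chroman-4-one, via cis-fused cycloadduct 11 (not isolated), via methoxy-tetrahydrochromenone 12 (not isolated)
Conditions: toluene, sealed tube, 60 → 90 °C; then 1 M HCl, THF, 0 °C → rt
Reagents that add atoms: none
Why: Proposed new method: the C5 sulfinyl and C4 carbonyl groups together lower the LUMO of the C5=C6 bond and both make C6 the acceptor carbon, so the CH2 terminus of 5 should bond to C6 (future C8a) and the methoxy-bearing terminus to C5 (future C4a), by a normal-demand Diels–Alder reaction or its stepwise Mukaiyama–Michael/ring-closure equivalent, which places the silyloxy carbon at C7; in cis-fused 11 the sulfinyl group and H-8a are syn, so thermal syn-elimination of benzenesulfenic acid (scavenged by excess diene) gives 12 and makes the sequence irreversible, and dilute acid then removes methanol (1,4-elimination across C5/C8) and the silyl group to leave the phenol ring; no base is present and C2–O1 is never broken, so C2 is retained; the closest known reactions are the cycloaddition/sulfoxide-pyrolysis benzannulations of 2-sulfinyl enones and sulfinylquinones and the cycloadditions of 3-acceptor-substituted chromones with this diene, none of which has been shown on a 5-sulfinyl-2,3-dihydro-4-pyranone.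

**Step 7**
Reactants: 13 (S)-7-hydroxy-2-[2-(4-methoxyphenyl)benzofuran-5-yl]chroman-4-one
Product: 14 (S)-7-methoxy-2-[2-(4-methoxyphenyl)benzofuran-5-yl]chroman-4-one
Conditions: MeOH (1.5 equiv), PPh3, DIAD, THF, 0 °C → rt
Reagents that add atoms: methanol, SMILES CO
Why: Mitsunobu etherification suits the acidic 7-OH (para to the C4 carbonyl), and its essentially neutral medium avoids the C3-enolate/E1cB opening to the 2'-hydroxychalcone through which flavanones racemise under carbonate/MeI conditions.

**Compound list**
1 | 4-hydroxy-3-iodobenzaldehyde | O=Cc1ccc(O)c(I)c1 | starting material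
2 | 4-ethynylanisole | C#Cc1ccc(OC)cc1 | starting material
3 | 4-hydroxy-3-[(4-methoxyphenyl)ethynyl]benzaldehyde | O=Cc1ccc(O)c(C#Cc2ccc(OC)cc2)c1 | intermediate
4 | 2-(4-methoxyphenyl)benzofuran-5-carbaldehyde | COc1ccc(-c2cc3cc(C=O)ccc3o2)cc1 | intermediate
5 | (E)-1-methoxy-3-(trimethylsilyloxy)buta-1,3-diene | CO/C=C/C(=C)O[Si](C)(C)C | starting material
6 | (S,E)-1-methoxy-5-[2-(4-methoxyphenyl)benzofuran-5-yl]-5-(trimethylsilyloxy)pent-1-en-3-one | COc1ccc(-c2cc3cc([C@H](CC(=O)/C=C/OC)O[Si](C)(C)C)ccc3o2)cc1 | intermediate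
7 | (S)-2-[2-(4-methoxyphenyl)benzofuran-5-yl]-2,3-dihydro-4H-pyran-4-one | COc1ccc(-c2cc3cc([C@@H]4CC(=O)C=CO4)ccc3o2)cc1 | intermediate
8 | (S)-5-iodo-2-[2-(4-methoxyphenyl)benzofuran-5-yl]-2,3-dihydro-4H-pyran-4-one | COc1ccc(-c2cc3cc([C@@H]4CC(=O)C(I)=CO4)ccc3o2)cc1 | intermediate
9 | (S)-2-[2-(4-methoxyphenyl)benzofuran-5-yl]-5-(phenylthio)-2,3-dihydro-4H-pyran-4-one | COc1ccc(-c2cc3cc([C@@H]4CC(=O)C(Sc5ccccc5)=CO4)ccc3o2)cc1 | intermediate
10 | (2S)-2-[2-(4-methoxyphenyl)benzofuran-5-yl]-5-(phenylsulfinyl)-2,3-dihydro-4H-pyran-4-one, epimers at sulfur | COc1ccc(-c2cc3cc([C@@H]4CC(=O)C(S(=O)c5ccccc5)=CO4)ccc3o2)cc1 | intermediate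
11 | (2S)-5-methoxy-2-[2-(4-methoxyphenyl)benzofuran-5-yl]-4a-(phenylsulfinyl)-7-(trimethylsilyloxy)-2,3,4a,5,8,8a-hexahydro-4H-chromen-4-one, cis ring fusion, other centres unspecified | COc1ccc(-c2cc3cc([C@@H]4CC(=O)C5(S(=O)c6ccccc6)C(OC)C=C(O[Si](C)(C)C)CC5O4)ccc3o2)cc1 | intermediate
12 | (2S)-5-methoxy-2-[2-(4-methoxyphenyl)benzofuran-5-yl]-7-(trimethylsilyloxy)-2,3,5,8-tetrahydro-4H-chromen-4-one, C5 unspecified | COc1ccc(-c2cc3cc([C@@H]4CC(=O)C5=C(CC(O[Si](C)(C)C)=CC5OC)O4)ccc3o2)cc1 | intermediate
13 | (S)-7-hydroxy-2-[2-(4-methoxyphenyl)benzofuran-5-yl]chroman-4-one | COc1ccc(-c2cc3cc([C@@H]4CC(=O)c5ccc(O)cc5O4)ccc3o2)cc1 | intermediate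
14 | (S)-7-methoxy-2-[2-(4-methoxyphenyl)benzofuran-5-yl]chroman-4-one | COc1ccc(-c2cc3cc([C@@H]4CC(=O)c5ccc(OC)cc5O4)ccc3o2)cc1 | target

Total step count: 7. Longest linear sequence: 7 steps (from 1).

**Steps most likely to fail**

Step 6 (labelled step). Donation from O1 into the enone may cancel much of the sulfinyl activation, so that thermal decay of the diene outruns cycloaddition. Alternatively, the addition may stop at an open-chain Michael stage and not close. The fallback uses known chemistry, buys ring A instead of building it, sets out from 4 and rejoins at 14.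
- Crossed Claisen condensation of methyl 2-hydroxy-4-methoxybenzoate with the lithium enolate of tert-butyl acetate gives tert-butyl 3-(2-hydroxy-4-methoxyphenyl)-3-oxopropanoate F1.
- Knoevenagel condensation of F1 with aldehyde 4 (piperidine/AcOH, toluene) gives tert-butyl 2-(2-hydroxy-4-methoxybenzoyl)-3-[2-(4-methoxyphenyl)benzofuran-5-yl]acrylate F2.
- A bifunctional cinchona-alkaloid thiourea, in the pseudoenantiomeric series that delivers 2S, catalyses the enantioselective 6-endo-trig oxa-Michael closure to tert-butyl (2S)-7-methoxy-2-[2-(4-methoxyphenyl)benzofuran-5-yl]-4-oxochromane-3-carboxylate F3.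
- TsOH in warm toluene cleaves the tert-butyl ester and decarboxylates F3 to 14.

Step 4. Thiolate may poison the catalyst, thiolate transfer may be slow, or the α-iodoenone may undergo protodeiodination, any of which would leave C5 without sulfur. The fallback reverses the polarity at C5, sets out from 8 and rejoins at 9.
- Pd(0)-catalysed stannylation of 8 with hexabutyldistannane gives (S)-2-[2-(4-methoxyphenyl)benzofuran-5-yl]-5-(tributylstannyl)-2,3-dihydro-4H-pyran-4-one F4.
- The C5–Sn bond, activated by both the tin β-effect and O1, undergoes ipso-sulfenylation with benzenesulfenyl chloride in CH2Cl2 at −78 °C. This should be faster than attack at benzofuran C3, and it gives 9.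

Step 2. Facial selectivity may erode with a poorly soluble, electron-rich, extended aldehyde, either through a slow catalysed path overtaken by silyl-cation background catalysis or through partial ionisation of the benzylic C–O bond during the acid stage. The fallback replaces Lewis-acid aldol catalysis by a hydrogen-bond-catalysed concerted cycloaddition with a different diene, sets out from 4 and rejoins at 7.
- Aldehyde 4 and commercial (E)-1-dimethylamino-3-(tert-butyldimethylsilyloxy)buta-1,3-diene react under (R,R)-1-naphthyl-TADDOL catalysis (toluene, −40 °C). This gives (6S)-4-(tert-butyldimethylsilyloxy)-N,N-dimethyl-6-[2-(4-methoxyphenyl)benzofuran-5-yl]-5,6-dihydro-2H-pyran-2-amine F5.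
- Acetyl chloride at −78 °C removes the amine and the silyl group without protic acid and gives 7.

**Further compounds**
F1 | step 6 | tert-butyl 3-(2-hydroxy-4-methoxyphenyl)-3-oxopropanoate | COc1ccc(C(=O)CC(=O)OC(C)(C)C)c(O)c1
F2 | step 6 | tert-butyl 2-(2-hydroxy-4-methoxybenzoyl)-3-[2-(4-methoxyphenyl)benzofuran-5-yl]acrylate (alkene geometry not defined) | COc1ccc(-c2cc3cc(C=C(C(=O)OC(C)(C)C)C(=O)c4ccc(OC)cc4O)ccc3o2)cc1
F3 | step 6 | tert-butyl (2S)-7-methoxy-2-[2-(4-methoxyphenyl)benzofuran-5-yl]-4-oxochromane-3-carboxylate (C3 epimers/enol) | COc1ccc(-c2cc3cc([C@@H]4C(C(=O)OC(C)(C)C)C(=O)c5ccc(OC)cc5O4)ccc3o2)cc1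
F4 | step 4 | (S)-2-[2-(4-methoxyphenyl)benzofuran-5-yl]-5-(tributylstannyl)-2,3-dihydro-4H-pyran-4-one | COc1ccc(-c2cc3cc([C@@H]4CC(=O)C([Sn](CCCC)(CCCC)CCCC)=CO4)ccc3o2)cc1
F5 | step 2 | (6S)-4-(tert-butyldimethylsilyloxy)-N,N-dimethyl-6-[2-(4-methoxyphenyl)benzofuran-5-yl]-5,6-dihydro-2H-pyran-2-amine (aminal carbon unspecified) | COc1ccc(-c2cc3cc([C@@H]4CC(O[Si](C)(C)C(C)(C)C)=CC(N(C)C)O4)ccc3o2)cc1
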